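**Retrosynthetic overview**
- The target comes from a 14-membered hydroxy lactone (C5 silyl ether, C13 epimer) by invertive acetylation at C13 and desilylation.
- Key disconnection C13–C14: the β-carbon of a preformed butenolide, unmasked from a 3-(bromomethyl)butenolide with CrCl2, acts as a homoenolate equivalent and adds to the C13 aldehyde. This closes the 14-membered ring and sets C13, C14 and the exocyclic methylene in one step.
- The bromomethyl butenolide comes from ring-closing metathesis of a 2-(bromomethyl)acrylate of a divinyl carbinol; C1 is set by asymmetric vinylation of the C1 enal.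
- The C1–C13 chain comes from two asymmetric vinylogous Mukaiyama aldol additions of the prenal silyl dienol ether to a C9–C13 enal acetal, itself made from the same dienol ether and trimethyl orthoformate.
- Ring order: five-membered lactone first (metathesis), 14-membered carbocycle last (key step).

Numbering and assumption: C1 = lactone O–CH, C2=C3(Me), C4H2, C5(OH), C6=C7(Me), C8H2, C9(OAc), C10=C11(Me), C12H2, C13(OAc), C14 = ring-fusion CH, C15 = C(=CH2), C17 = lactone C=O; the target is taken as drawn, (1S,5S,9S,13S,14S), all-E, trans-fused lactone; chiral promoters, ligands and catalysts are not counted as starting materials.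

**Step 1**
Reactants: 1 3-methylbut-2-enal
Product: 2 (1E)-tert-butyl(dimethyl)[(3-methylbuta-1,3-dien-1-yl)oxy]silane
Conditions: TBSOTf, Et3N, Et2O, 0 °C → rt
Reagents that add atoms: tert-butyldimethylsilyl trifluoromethanesulfonate, CC(C)(C)[Si](C)(C)OS(=O)(=O)C(F)(F)F
Why: Soft enolisation (silyl triflate and amine) removes a γ-proton of the enal and traps the extended enolate on oxygen as the silyl dienol ether; no stereocentre is formed.

**Step 2**
Reactants: 2 (1E)-tert-butyl(dimethyl)[(3-methylbuta-1,3-dien-1-yl)oxy]silane; 3 trimethyl orthoformate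
Product: 4 (2E)-5,5-dimethoxy-3-methylpent-2-enal
Conditions: HC(OMe)3 (3 equiv), ZnBr2 (10 mol %), CH2Cl2, −20 °C → rt
Reagents that add atoms: none
Why: Vinylogous Mukaiyama-type alkylation with an orthoester: the dimethoxycarbenium ion attacks the γ-terminus of the dienol ether, the s-trans diene gives the E enal, and the product acetal is too weakly ionised by ZnBr2 to react again.

**Step 3**
Reactants: 4 (2E)-5,5-dimethoxy-3-methylpent-2-enal; 2 (1E)-tert-butyl(dimethyl)[(3-methylbuta-1,3-dien-1-yl)oxy]silane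
Product: 5 (2E,5S,6E)-5-hydroxy-9,9-dimethoxy-3,7-dimethylnona-2,6-dienal
Conditions: (4R)-4-(1H-indol-3-ylmethyl)-2-phenyl-3-tosyl-1,3,2-oxazaborolidin-5-one (30 mol %, from N-tosyl-D-tryptophan and PhBCl2), i-PrOH (1.1 equiv), EtCN, −78 °C; 4 (2 equiv), 2 (1 equiv, added slowly)
Reagents that add atoms: none
Why: Vinylogous Mukaiyama aldol of an aldehyde-derived silyl dienol ether under a tryptophan-derived oxazaborolidinone: the γ-carbon attacks the Si face of the boron-bound enal (the D-series promoter is taken to shield the Re face), giving the 5S carbinol (target C9) and an E enal from the s-trans diene, while keeping 2 limiting curbs a second addition to the product enal.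

**Step 4**
Reactants: 5 (2E,5S,6E)-5-hydroxy-9,9-dimethoxy-3,7-dimethylnona-2,6-dienal
Product: 6 (2E,5S,6E)-5-acetoxy-9,9-dimethoxy-3,7-dimethylnona-2,6-dienal
Conditions: Ac2O, pyridine, DMAP (5 mol %), CH2Cl2, 0 °C
Reagents that add atoms: acetic anhydride, CC(=O)OC(C)=O
Why: DMAP-catalysed acylation of the secondary alcohol under weakly basic conditions that do not trigger vinylogous elimination of the δ-acetate; the stereocentre is untouched.

**Step 5**
Reactants: 6 (2E,5S,6E)-5-acetoxy-9,9-dimethoxy-3,7-dimethylnona-2,6-dienal; 2 (1E)-tert-butyl(dimethyl)[(3-methylbuta-1,3-dien-1-yl)oxy]silane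
Product: 7 (2E,5S,6E,9S,10E)-9-acetoxy-5-hydroxy-13,13-dimethoxy-3,7,11-trimethyltrideca-2,6,10-trienal
Conditions: same oxazaborolidinone as step 3 (30 mol %), i-PrOH (1.1 equiv), EtCN, −78 °C; 6 (1.5 equiv, excess recovered), 2 (1 equiv, added slowly)
Reagents that add atoms: none
Why: Second vinylogous Mukaiyama aldol under the same promoter control: Si-face γ-attack sets 5S (target C5) and the E-C2=C3 alkene, and the remote C9 centre does not influence the facial choice.

**Step 6**
Reactants: 7 (2E,5S,6E,9S,10E)-9-acetoxy-5-hydroxy-13,13-dimethoxy-3,7,11-trimethyltrideca-2,6,10-trienal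
Product: 8 (2E,5S,6E,9S,10E)-9-acetoxy-5-{[tert-butyl(dimethyl)silyl]oxy}-13,13-dimethoxy-3,7,11-trimethyltrideca-2,6,10-trienal
Conditions: TBSCl, imidazole, DMF, 0 °C → rt
Reagents that add atoms: tert-butyl(chloro)dimethylsilane, CC(C)(C)[Si](C)(C)Cl
Why: Standard silylation marks the C5 oxygen as the one that stays free in the target and keeps it apart from the C1 and C13 hydroxyls formed later.

**Step 7**
Reactants: 8 (2E,5S,6E,9S,10E)-9-acetoxy-5-{[tert-butyl(dimethyl)silyl]oxy}-13,13-dimethoxy-3,7,11-trimethyltrideca-2,6,10-trienal; 9 vinylmagnesium bromide (CH2=CHMgBr)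
Product: 10 (3R,4E,7S,8E,11S,12E)-7-{[tert-butyl(dimethyl)silyl]oxy}-3-hydroxy-15,15-dimethoxy-5,9,13-trimethylpentadeca-1,4,8,12-tetraen-11-yl acetate
Conditions: CH2=CHMgBr (3 equiv), ZnCl2 (1.5 equiv), Et2O, 0 °C; 1,4-dioxane, filter; (+)-DAIB (10 mol %), toluene, −20 → 0 °C; aq. NH4Cl
Reagents that add atoms: none
Why: Amino-alcohol-catalysed asymmetric 1,2-addition of a vinylzinc reagent (Noyori–Oppolzer type): (+)-DAIB, the mirror image of the ligand that delivers to the Si face, transfers vinyl to the Re face of the enal and sets 3R (target C1) under reagent control, and the organozinc leaves acetate, acetal and silyl ether alone.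

**Step 8**
Reactants: 10 (3R,4E,7S,8E,11S,12E)-7-{[tert-butyl(dimethyl)silyl]oxy}-3-hydroxy-15,15-dimethoxy-5,9,13-trimethylpentadeca-1,4,8,12-tetraen-11-yl acetate; 11 2-(bromomethyl)prop-2-enoic acid
Product: 12 (3R,4E,7S,8E,11S,12E)-11-acetoxy-7-{[tert-butyl(dimethyl)silyl]oxy}-15,15-dimethoxy-5,9,13-trimethylpentadeca-1,4,8,12-tetraen-3-yl 2-(bromomethyl)prop-2-enoate
Conditions: DCC, DMAP (5 mol %), CH2Cl2, −20 → 0 °C
Reagents that add atoms: none
Why: Steglich esterification acylates the bis-allylic alcohol under neutral conditions with retention at C1, and low temperature with little DMAP avoids substitution of the allylic bromide.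

**Step 9**
Reactants: 12 (3R,4E,7S,8E,11S,12E)-11-acetoxy-7-{[tert-butyl(dimethyl)silyl]oxy}-15,15-dimethoxy-5,9,13-trimethylpentadeca-1,4,8,12-tetraen-3-yl 2-(bromomethyl)prop-2-enoate
Product: 13 (5S)-3-(bromomethyl)-5-[(1E,4S,5E,8S,9E)-8-acetoxy-4-{[tert-butyl(dimethyl)silyl]oxy}-12,12-dimethoxy-2,6,10-trimethyldodeca-1,5,9-trien-1-yl]furan-2(5H)-one
Conditions: second-generation Hoveyda–Grubbs catalyst (5 mol %), toluene (5 mM), 60 °C
Reagents that add atoms: none
Why: Ring-closing metathesis: the ruthenium carbene loads on the only monosubstituted alkene and closes onto the acrylate methylene to give the five-membered butenolide with loss of ethene, while the trisubstituted alkenes are inert and C1 is untouched (its descriptor becomes S by priority change only).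

**Step 10**
Reactants: 13 (5S)-3-(bromomethyl)-5-[(1E,4S,5E,8S,9E)-8-acetoxy-4-{[tert-butyl(dimethyl)silyl]oxy}-12,12-dimethoxy-2,6,10-trimethyldodeca-1,5,9-trien-1-yl]furan-2(5H)-one
Product: 14 (5S)-3-(bromomethyl)-5-[(1E,4S,5E,8S,9E)-8-acetoxy-4-{[tert-butyl(dimethyl)silyl]oxy}-2,6,10-trimethyl-12-oxododeca-1,5,9-trien-1-yl]furan-2(5H)-one
Conditions: 10% aq. oxalic acid on SiO2, CH2Cl2, rt; filtered and used at once
Reagents that add atoms: water, O
Why: Heterogeneous, weakly acidic acetal hydrolysis frees the C13 aldehyde faster than it enolises into conjugation and leaves the secondary silyl ether, the allylic acetate and the allylic bromide intact.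

**Step 11**
Reactants: 14 (5S)-3-(bromomethyl)-5-[(1E,4S,5E,8S,9E)-8-acetoxy-4-{[tert-butyl(dimethyl)silyl]oxy}-2,6,10-trimethyl-12-oxododeca-1,5,9-trien-1-yl]furan-2(5H)-one
Product: 15 (1S,5S,9S,13R,14S)-9-acetoxy-5-{[tert-butyl(dimethyl)silyl]oxy}-13-hydroxy macrocyclic α-methylene lactone (target numbering; the 13-epi, 13-deacetyl, 5-O-silyl target)
Conditions: CrCl2 (10 equiv), THF, rt, 14 added by syringe pump over 12 h (2 mM final); aq. NH4Cl
Reagents that add atoms: none
Why: Proposed new method: two CrCl2 reduce the allylic bromide to an allylchromium species whose γ-carbon is the lactone β-carbon C14 (a homoenolate equivalent), which adds to the tethered aldehyde with allylic transposition through a Zimmerman–Traxler chair on the butenolide face opposite to the C1–C2 bond (trans lactone, 14S) and with the aldehyde chain equatorial (13R), moving the alkene to the exocyclic position; the closest known chemistry is the intermolecular Cr-, Zn- or In-mediated Barbier addition of 3-(bromomethyl)furan-2(5H)-ones to aldehydes and the Nozaki–Hiyama allyl bromide–aldehyde macrocyclisations used for 14-membered cembranoids.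

**Step 12**
Reactants: 15 (1S,5S,9S,13R,14S)-9-acetoxy-5-{[tert-butyl(dimethyl)silyl]oxy}-13-hydroxy macrocyclic α-methylene lactone
Product: 16 (1S,5S,9S,13S,14S)-9,13-diacetoxy-5-{[tert-butyl(dimethyl)silyl]oxy} macrocyclic α-methylene lactone (the 5-O-silyl target)
Conditions: AcOH, PPh3, DIAD, toluene, 0 °C → rt
Reagents that add atoms: acetic acid, CC(=O)O
Why: Mitsunobu reaction: acetate displaces the alkoxyphosphonium of the 13R alcohol with SN2 inversion, so the acetate is installed and C13 is corrected to S in the same operation.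

**Step 13**
Reactants: 16 (1S,5S,9S,13S,14S)-9,13-diacetoxy-5-{[tert-butyl(dimethyl)silyl]oxy} macrocyclic α-methylene lactone
Product: 17 CNP0418981.1, (1S,5S,9S,13S,14S)-9,13-diacetoxy-5-hydroxy macrocyclic α-methylene lactone
Conditions: HF·pyridine, pyridine, THF, 0 °C → rt
Reagents that add atoms: none
Why: Buffered fluoride desilylation removes the silyl ether without touching the two acetates, the Michael-acceptor lactone or any stereocentre.

**Compound list**
1 | 3-methylbut-2-enal | CC(C)=CC=O | starting material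
2 | (1E)-tert-butyl(dimethyl)[(3-methylbuta-1,3-dien-1-yl)oxy]silane | C=C(C)/C=C/O[Si](C)(C)C(C)(C)C | intermediate
3 | trimethyl orthoformate | COC(OC)OC | starting material
4 | (2E)-5,5-dimethoxy-3-methylpent-2-enal | O=C/C=C(\C)CC(OC)OC | intermediate
5 | (2E,5S,6E)-5-hydroxy-9,9-dimethoxy-3,7-dimethylnona-2,6-dienal | O=C/C=C(\C)C[C@H](O)/C=C(\C)CC(OC)OC | intermediate
6 | (2E,5S,6E)-5-acetoxy-9,9-dimethoxy-3,7-dimethylnona-2,6-dienal | O=C/C=C(\C)C[C@H](OC(C)=O)/C=C(\C)CC(OC)OC | intermediate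
7 | (2E,5S,6E,9S,10E)-9-acetoxy-5-hydroxy-13,13-dimethoxy-3,7,11-trimethyltrideca-2,6,10-trienal | O=C/C=C(\C)C[C@H](O)/C=C(\C)C[C@H](OC(C)=O)/C=C(\C)CC(OC)OC | intermediate
8 | (2E,5S,6E,9S,10E)-9-acetoxy-5-{[tert-butyl(dimethyl)silyl]oxy}-13,13-dimethoxy-3,7,11-trimethyltrideca-2,6,10-trienal | O=C/C=C(\C)C[C@H](O[Si](C)(C)C(C)(C)C)/C=C(\C)C[C@H](OC(C)=O)/C=C(\C)CC(OC)OC | intermediate
9 | vinylmagnesium bromide | C=C[Mg]Br | starting material
10 | (3R,4E,7S,8E,11S,12E)-7-{[tert-butyl(dimethyl)silyl]oxy}-3-hydroxy-15,15-dimethoxy-5,9,13-trimethylpentadeca-1,4,8,12-tetraen-11-yl acetate | O[C@H](C=C)/C=C(\C)C[C@H](O[Si](C)(C)C(C)(C)C)/C=C(\C)C[C@H](OC(C)=O)/C=C(\C)CC(OC)OC | intermediate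
11 | 2-(bromomethyl)prop-2-enoic acid | C=C(CBr)C(=O)O | starting material
12 | (3R,4E,7S,8E,11S,12E)-11-acetoxy-7-{[tert-butyl(dimethyl)silyl]oxy}-15,15-dimethoxy-5,9,13-trimethylpentadeca-1,4,8,12-tetraen-3-yl 2-(bromomethyl)prop-2-enoate | C=C(CBr)C(=O)O[C@H](C=C)/C=C(\C)C[C@H](O[Si](C)(C)C(C)(C)C)/C=C(\C)C[C@H](OC(C)=O)/C=C(\C)CC(OC)OC | intermediate
13 | (5S)-3-(bromomethyl)-5-[(1E,4S,5E,8S,9E)-8-acetoxy-4-{[tert-butyl(dimethyl)silyl]oxy}-12,12-dimethoxy-2,6,10-trimethyldodeca-1,5,9-trien-1-yl]furan-2(5H)-one | O=C1O[C@H](C=C1CBr)/C=C(\C)C[C@H](O[Si](C)(C)C(C)(C)C)/C=C(\C)C[C@H](OC(C)=O)/C=C(\C)CC(OC)OC | intermediate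
14 | (5S)-3-(bromomethyl)-5-[(1E,4S,5E,8S,9E)-8-acetoxy-4-{[tert-butyl(dimethyl)silyl]oxy}-2,6,10-trimethyl-12-oxododeca-1,5,9-trien-1-yl]furan-2(5H)-one | O=C1O[C@H](C=C1CBr)/C=C(\C)C[C@H](O[Si](C)(C)C(C)(C)C)/C=C(\C)C[C@H](OC(C)=O)/C=C(\C)CC=O | intermediate
15 | (1S,5S,9S,13R,14S)-9-acetoxy-5-{[tert-butyl(dimethyl)silyl]oxy}-13-hydroxy macrocyclic α-methylene lactone (13-epi, 13-deacetyl, 5-O-silyl target) | C=C1C(=O)O[C@H]2/C=C(\C)C[C@H](O[Si](C)(C)C(C)(C)C)/C=C(\C)C[C@H](OC(C)=O)/C=C(\C)C[C@@H](O)[C@H]12 | intermediate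
16 | (1S,5S,9S,13S,14S)-9,13-diacetoxy-5-{[tert-butyl(dimethyl)silyl]oxy} macrocyclic α-methylene lactone (5-O-silyl target) | C=C1C(=O)O[C@H]2/C=C(\C)C[C@H](O[Si](C)(C)C(C)(C)C)/C=C(\C)C[C@H](OC(C)=O)/C=C(\C)C[C@H](OC(C)=O)[C@H]12 | intermediate
17 | CNP0418981.1 | C=C1C(=O)O[C@H]2/C=C(\C)C[C@H](O)/C=C(\C)C[C@H](OC(C)=O)/C=C(\C)C[C@H](OC(C)=O)[C@H]12 | target

**Step count**
Total step count: 13. Longest linear sequence: 13 steps (1 → 17).

**Three steps most likely to fail**

Step 11 (macrocyclisation). Risks are oligomerisation, isomerisation of the β,γ-unsaturated aldehyde, and a diastereomer other than the predicted (13R,14S) one. The fallback sets out from 10 and comes back at 16. Commercial ethyl 2-[(trimethylsilyl)methyl]prop-2-enoate is saponified (LiOH, THF/H2O) to 2-[(trimethylsilyl)methyl]prop-2-enoic acid F1. Alcohol 10 is esterified with it (DCC, DMAP) to the 2-[(trimethylsilyl)methyl]prop-2-enoate of 10 F2. Metathesis as in step 9 gives the 3-[(trimethylsilyl)methyl]butenolide acetal F3, and oxalic acid on SiO2 gives the allylsilane aldehyde F4. BF3·OEt2 in CH2Cl2 at −78 °C and 2 mM then closes the ring by a Hosomi–Sakurai addition through an open antiperiplanar transition state, which favours the syn-type adduct, that is the (13S)-alcohol F5. Ac2O, pyridine and DMAP convert it into 16, so steps 11 and 12 are both bypassed.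

Step 12 (Mitsunobu acetate inversion). The alcohol is flanked by the ring-fusion carbon, acetic acid is a weak Mitsunobu nucleophile, and elimination towards a diene or phosphine addition to the methylene lactone can compete. The fallback sets out from 15 and comes back at 16. ClCH2SO2Cl and pyridine in CH2Cl2 at 0 °C give the 13-O-chloromethanesulfonate of 15 F6. CsOAc with 18-crown-6 in toluene at 50 °C displaces it with inversion to give 16.

Step 5 (second vinylogous aldol). The product enal resembles the substrate enal, so over-addition and modest enantiocontrol are possible on a valuable aldehyde. The fallback sets out from 6 and comes back at 8. 3-Methylbut-2-enoyl chloride and morpholine (2 equiv) give 4-(3-methylbut-2-enoyl)morpholine F7. LiN(i-Pr)2 and TBSCl in THF at −78 °C give the N,O-silyl ketene acetal 4-[(1Z)-1-{[tert-butyl(dimethyl)silyl]oxy}-3-methylbuta-1,3-dien-1-yl]morpholine F8. Under SiCl4 and Denmark's (S,S)-bisphosphoramide catalyst (5 mol %) in CH2Cl2 at −78 °C, F8 adds through its γ-carbon to the Si face of 6 and gives the (5S)-hydroxy morpholine amide F9; this product is an amide and cannot react a second time. TBSOTf and 2,6-lutidine give the silyl ether amide F10. Cp2Zr(H)Cl in THF at rt reduces the tertiary amide to the aldehyde in the presence of the acetate and gives 8.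

**Further compounds**
F1 | step 11 | 2-[(trimethylsilyl)methyl]prop-2-enoic acid | C=C(C[Si](C)(C)C)C(=O)O
F2 | step 11 | (3R,4E,7S,8E,11S,12E)-11-acetoxy-7-{[tert-butyl(dimethyl)silyl]oxy}-15,15-dimethoxy-5,9,13-trimethylpentadeca-1,4,8,12-tetraen-3-yl 2-[(trimethylsilyl)methyl]prop-2-enoate | C=C(C[Si](C)(C)C)C(=O)O[C@H](C=C)/C=C(\C)C[C@H](O[Si](C)(C)C(C)(C)C)/C=C(\C)C[C@H](OC(C)=O)/C=C(\C)CC(OC)OC
F3 | step 11 | (5S)-5-[(1E,4S,5E,8S,9E)-8-acetoxy-4-{[tert-butyl(dimethyl)silyl]oxy}-12,12-dimethoxy-2,6,10-trimethyldodeca-1,5,9-trien-1-yl]-3-[(trimethylsilyl)methyl]furan-2(5H)-one | O=C1O[C@H](C=C1C[Si](C)(C)C)/C=C(\C)C[C@H](O[Si](C)(C)C(C)(C)C)/C=C(\C)C[C@H](OC(C)=O)/C=C(\C)CC(OC)OC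
F4 | step 11 | (5S)-5-[(1E,4S,5E,8S,9E)-8-acetoxy-4-{[tert-butyl(dimethyl)silyl]oxy}-2,6,10-trimethyl-12-oxododeca-1,5,9-trien-1-yl]-3-[(trimethylsilyl)methyl]furan-2(5H)-one | O=C1O[C@H](C=C1C[Si](C)(C)C)/C=C(\C)C[C@H](O[Si](C)(C)C(C)(C)C)/C=C(\C)C[C@H](OC(C)=O)/C=C(\C)CC=O
F5 | step 11 | (1S,5S,9S,13S,14S)-9-acetoxy-5-{[tert-butyl(dimethyl)silyl]oxy}-13-hydroxy macrocyclic α-methylene lactone (C13 epimer of 15) | C=C1C(=O)O[C@H]2/C=C(\C)C[C@H](O[Si](C)(C)C(C)(C)C)/C=C(\C)C[C@H](OC(C)=O)/C=C(\C)C[C@H](O)[C@H]12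
F6 | step 12 | 13-O-chloromethanesulfonate of 15, (1S,5S,9S,13R,14R) | C=C1C(=O)O[C@H]2/C=C(\C)C[C@H](O[Si](C)(C)C(C)(C)C)/C=C(\C)C[C@H](OC(C)=O)/C=C(\C)C[C@@H](OS(=O)(=O)CCl)[C@H]12
F7 | step 5 | 4-(3-methylbut-2-enoyl)morpholine | CC(C)=CC(=O)N1CCOCC1
F8 | step 5 | 4-[(1Z)-1-{[tert-butyl(dimethyl)silyl]oxy}-3-methylbuta-1,3-dien-1-yl]morpholine | C=C(C)/C=C(\O[Si](C)(C)C(C)(C)C)N1CCOCC1
F9 | step 5 | (2E,5S,6E,9S,10E)-9-acetoxy-5-hydroxy-13,13-dimethoxy-3,7,11-trimethyl-1-(morpholin-4-yl)trideca-2,6,10-trien-1-one | O=C(/C=C(\C)C[C@H](O)/C=C(\C)C[C@H](OC(C)=O)/C=C(\C)CC(OC)OC)N1CCOCC1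
F10 | step 5 | (2E,5S,6E,9S,10E)-9-acetoxy-5-{[tert-butyl(dimethyl)silyl]oxy}-13,13-dimethoxy-3,7,11-trimethyl-1-(morpholin-4-yl)trideca-2,6,10-trien-1-one | O=C(/C=C(\C)C[C@H](O[Si](C)(C)C(C)(C)C)/C=C(\C)C[C@H](OC(C)=O)/C=C(\C)CC(OC)OC)N1CCOCC1
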